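**Opening.** Count the fresh partner.

| flask | substrate | fresh partner | coupling partner | temperature | remark | time |
|---|---|---|---|---|---|---|
| red | 20 mM | 0.80 equiv | 2.7 equiv | 50 °C | run made earlier |  |
| amber | 10 mM | 0.80 equiv | 4 equiv | 50 °C | run made earlier |  |
| dawn | 20 mM | 1.60 equiv | 4.00 equiv | 50 °C |  | 10 min |
| spring | 20 mM | 0.800 equiv | 4.00 equiv | 50 °C |  | 10 min |

- red (time / min: target / %, substrate / %): 0.417: 1, 72; 1.33: 3, 43; 2.50: 15, 22; 4.00: 26, 11
- amber (time / min: target / %, substrate / %): 0.833: 2, 58; 2.00: 4, 36; 2.50: 6, 29; 4.00: 16, 14

(each reading ± 1.5 percentage points)

- the winner by amount of target, in percent of the substrate charged; "neither" if no more than 2 percentage points parts them (dawn / spring / neither)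
- how much target is there at the end, in percent of the substrate charged: dawn
- how much target is there at the end, in percent of the substrate charged: spring

- a reading or a percentage of target counts all its forms, free or not

**First instants.** In the red run, substrate is the quick mover. By 1.33 min it reads 43 %, yet target reads 3 %. So 54.0 % of the charge stands in some unread form, and this reading carries the scatter.

**The middle.** By 4.00 min, red shows substrate at 11 % and target at 26 %. The unread share is now 63.0 %. Substrate is nearly used, so what matters next is how that unread share becomes target.

**The end.** This reckoning, not the forecast's, assumes that each target carries one fresh partner. Fresh partner is then the limiting reagent in spring, and target there is held to C = 80.0 % of the substrate charged, the fresh-partner ceiling. Dawn charges 1.60 equiv, so there the substrate charge is the limit. C gives room, not a time. The reckoning commits to dawn as winner and to spring short of C at 10 min.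

**The forecast.** It names dawn, with 76 % for dawn and 69 % for spring. Its ground for the winner: “Doubling the fresh partner speeds the first step modestly”.

**The result.** Dawn gives 72.5 % and spring 52.1 %, crystals counted in, so dawn wins.

    substrate + coupling partner → open intermediate (k = 16.0 M⁻¹ min⁻¹, Ea = 55.0 kJ mol⁻¹)
    coupling partner + fresh partner → second intermediate (k = 8.30 M⁻¹ min⁻¹, Ea = 57.0 kJ mol⁻¹)
    open intermediate + second intermediate → target (k = 30.0 M⁻¹ min⁻¹, Ea = 39.0 kJ mol⁻¹)
    2 second intermediate → homo product (k = 21.0 M⁻¹ min⁻¹, Ea = 61.0 kJ mol⁻¹)
    crystals ⇌ target, rate k5*(cs5 - [target]) while solid is left; crystals form when [target] > cs5 (solubility = 2.20 mM, k = 12.0 min⁻¹)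
    (constants at 50 °C)

**The ledger.** In spring, reckoned at the charged concentrations, substrate has a half-life of 0.54 min by its step into open intermediate alone, against 5.2 min for coupling partner by its step into second intermediate alone. At 10 min spring holds 47.9 % as open intermediate, with 1.67 % of its fresh partner left, and at 100 min open intermediate still stands at 42.4 %, with fresh partner at 0 %. At 100 min, spring's homo product stands at 2.24 mM, two fresh partner each, which takes 22.4 % of the substrate charged from C and leaves 57.6 %, the 57.6 % of target then present. The neighbour of dawn with 0.400 equiv of fresh partner has a ceiling of 40.0 % and holds 31.8 % of target at 10 min.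

(All runs come from a simulation for an exercise.)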